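**Plan**

Numbering: lactone carbonyl C1, ring carbinol C5, chain carbinols C7, C9, C11 and C15, terminal methyl C26. In the 5,6-dihydropyran-2-one ring the bonds O–C5 and C4–C5 meet at C5, the only ring stereocentre. The ring is therefore cut there into the C5–C26 aldehyde and a four-carbon 1-oxygenated diene (C1–C4), which is what allows a hetero-Diels–Alder closure.
Behind the aldehyde the chain is cut at C5–C6 (allylation, one extra carbon removed afterwards), at C10–C11 (vinylogous aldol of an acetoacetate dienolate that supplies C7–C10), and at C13–C14 and C16–C17 (two Grignard openings around an epichlorohydrin-derived epoxide).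
Forward, the chain grows linearly from the C26 end to the fully silylated aldehyde. The single ring closes in the cycloaddition and is then brought to the lactone level by reduction, allylic transposition and oxidation, before global desilylation.
Stereochemistry: C15 from (S)-epichlorohydrin; C11 from a titanium–BINOL-catalysed aldol; C9 from a chelation-controlled 1,3-syn reduction; C7 from a reagent-controlled allylboration; C5 from the chiral chromium–salen catalyst.

Key step: step 13

Assumption: the Si-face delivery ascribed to the (S)-BINOL–titanium and (S,S)-salen–chromium catalysts is the sense they are understood to show with simple unbranched aldehydes; both ligands are available in either hand.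

**Route**

Step 1
Reactants: 1 1-bromodecane; 2 (S)-epichlorohydrin
Product: 4 (S)-1-chlorotridecan-2-ol, via decylmagnesium bromide 3 (not isolated)
Conditions: Mg, THF, reflux; then 2, CuI (10 mol%), THF, −40 to 0 °C; H2O
Reagents that add atoms: none
Why: Copper-catalysed Grignard opening of the epoxide (SN2 at the unsubstituted ring carbon, faster than chloride displacement) forms C16–C17 and leaves the stereocentre of 2, the future C15, untouched.

Step 2
Reactants: 4 (S)-1-chlorotridecan-2-ol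
Product: 5 (S)-2-undecyloxirane
Conditions: NaOH (powdered), Et2O, rt
Reagents that add atoms: none
Why: Intramolecular Williamson ether synthesis (3-exo-tet displacement of chloride by the alkoxide) closes the C14–C15 epoxide while the C15–O bond stays intact.

Step 3
Reactants: 5 (S)-2-undecyloxirane; 6 but-3-en-1-ylmagnesium bromide
Product: 7 (S)-heptadec-1-en-6-ol
Conditions: CuI (10 mol%), THF, −40 to 0 °C; H2O
Reagents that add atoms: none
Why: Copper-catalysed Grignard opening at the terminal epoxide carbon forms C13–C14, brings in C11–C13 with a terminal alkene as a masked C11 aldehyde, and frees the C15 hydroxyl without touching its configuration.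

Step 4
Reactants: 7 (S)-heptadec-1-en-6-ol
Product: 8 (S)-tert-butyl(heptadec-1-en-6-yloxy)dimethylsilane
Conditions: TBSCl, imidazole, DMF, rt
Reagents that add atoms: tert-butyldimethylsilyl chloride, CC(C)(C)[Si](C)(C)Cl
Why: Imidazole-promoted silylation protects the C15 hydroxyl as a TBS ether that should survive every later step up to the final acid treatment.

Step 5
Reactants: 8 (S)-tert-butyl(heptadec-1-en-6-yloxy)dimethylsilane
Product: 10 (S)-5-(tert-butyldimethylsilyloxy)hexadecanal, via ozonide 9 (not isolated)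
Conditions: O3, CH2Cl2, −78 °C; then PPh3, −78 °C to rt
Reagents that add atoms: ozone, [O-][O+]=O
Why: Ozonolysis with phosphine reduction of the ozonide cleaves the terminal alkene to the C11 aldehyde without over-oxidation.

Step 6
Reactants: 10 (S)-5-(tert-butyldimethylsilyloxy)hexadecanal; 11 1-methoxy-1,3-bis(trimethylsilyloxy)buta-1,3-diene
Product: 13 methyl (5R,9S)-9-(tert-butyldimethylsilyloxy)-5-hydroxy-3-oxoicosanoate, via bis-silyl aldol adduct 12 (not isolated)
Conditions: Ti(OiPr)4/(S)-BINOL (1:1, 10 mol%), 4 Å MS, THF, −78 °C to rt; then TFA (cat.), THF, −78 to 0 °C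
Reagents that add atoms: none
Why: Catalytic asymmetric vinylogous Mukaiyama aldol, in which the titanium–BINOL Lewis acid activates the aldehyde and the bis-silyl dienolate of methyl acetoacetate attacks through its terminal carbon on the Si face, forming C10–C11 and setting C11 on an aldehyde with no nearby stereocentre to interfere.

Step 7
Reactants: 13 methyl (5R,9S)-9-(tert-butyldimethylsilyloxy)-5-hydroxy-3-oxoicosanoate
Product: 15 methyl (3R,5R,9S)-9-(tert-butyldimethylsilyloxy)-3,5-dihydroxyicosanoate, via diethylborinate chelate 14 (not isolated)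
Conditions: Et2BOMe, THF/MeOH (4:1), −78 °C; NaBH4; then MeOH co-evaporation
Reagents that add atoms: none
Why: Narasaka–Prasad reduction, in which the diethylboron chelate of the β-hydroxy ketone fixes a half-chair that external hydride attacks axially, gives the 1,3-syn diol and so sets C9 from C11.

Step 8
Reactants: 15 methyl (3R,5R,9S)-9-(tert-butyldimethylsilyloxy)-3,5-dihydroxyicosanoate
Product: 16 methyl (3R,5R,9S)-3,5,9-tris(tert-butyldimethylsilyloxy)icosanoate
Conditions: TBSOTf, 2,6-lutidine, CH2Cl2, −78 to 0 °C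
Reagents that add atoms: tert-butyldimethylsilyl trifluoromethanesulfonate, CC(C)(C)[Si](C)(C)OS(=O)(=O)C(F)(F)F
Why: Silylation with the silyl triflate and a hindered base caps both secondary hydroxyls quickly at low temperature, before lactonisation or β-elimination of the β-hydroxy ester can compete.

Step 9
Reactants: 16 methyl (3R,5R,9S)-3,5,9-tris(tert-butyldimethylsilyloxy)icosanoate
Product: 18 (3R,5R,9S)-3,5,9-tris(tert-butyldimethylsilyloxy)icosanal, via aluminium hemiacetal 17 (not isolated)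
Conditions: iBu2AlH (1.1 equiv), CH2Cl2, −78 °C; MeOH, then aq. potassium sodium tartrate
Reagents that add atoms: none
Why: Partial ester reduction, in which the tetrahedral aluminium hemiacetal persists at −78 °C until hydrolytic work-up, so the C7 aldehyde is released only after the hydride has been quenched.

Step 10
Reactants: 18 (3R,5R,9S)-3,5,9-tris(tert-butyldimethylsilyloxy)icosanal
Product: 20 (4S,6S,8R,12S)-6,8,12-tris(tert-butyldimethylsilyloxy)tricos-1-en-4-ol, via diisopinocampheylborinate 19 (not isolated)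
Conditions: (−)-Ipc2B(allyl), Et2O, −78 °C; then 3 M NaOH, 30% H2O2, rt
Reagents that add atoms: (−)-B-allyldiisopinocampheylborane, C=CCB([C@@H]1C[C@@H]2C[C@H]([C@H]1C)C2(C)C)[C@@H]1C[C@@H]2C[C@H]([C@H]1C)C2(C)C
Why: Brown allylation, in which allyl transfer through a closed chair-like six-membered transition state is steered to the Si face by the isopinocampheyl groups on boron, forms C6–C7 and sets C7 syn to C9 irrespective of the weak bias of the β-silyloxy centre.

Step 11
Reactants: 20 (4S,6S,8R,12S)-6,8,12-tris(tert-butyldimethylsilyloxy)tricos-1-en-4-ol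
Product: 21 (4S,6R,8R,12S)-4,6,8,12-tetrakis(tert-butyldimethylsilyloxy)tricos-1-ene
Conditions: TBSOTf, 2,6-lutidine, CH2Cl2, −78 to 0 °C
Reagents that add atoms: tert-butyldimethylsilyl trifluoromethanesulfonate, CC(C)(C)[Si](C)(C)OS(=O)(=O)C(F)(F)F
Why: Silyl triflate silylation of the hindered C7 hydroxyl completes a uniform, non-chelating TBS protection of all four carbinols.

Step 12
Reactants: 21 (4S,6R,8R,12S)-4,6,8,12-tetrakis(tert-butyldimethylsilyloxy)tricos-1-ene
Product: 23 (3R,5R,7R,11S)-3,5,7,11-tetrakis(tert-butyldimethylsilyloxy)docosanal, via ozonide 22 (not isolated)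
Conditions: O3, CH2Cl2, −78 °C; then PPh3, −78 °C to rt
Reagents that add atoms: ozone, [O-][O+]=O
Why: Ozonolysis with reductive work-up removes the extra terminal carbon and unveils the C5 aldehyde, which has no α-stereocentre to epimerise.

Step 13
Reactants: 23 (3R,5R,7R,11S)-3,5,7,11-tetrakis(tert-butyldimethylsilyloxy)docosanal; 24 Danishefsky's diene, (E)-1-methoxy-3-(trimethylsilyloxy)buta-1,3-diene
Product: 26 (R)-2-[(2S,4R,6R,10S)-2,4,6,10-tetrakis(tert-butyldimethylsilyloxy)henicosyl]-2,3-dihydro-4H-pyran-4-one, via silyl enol ether cycloadduct 25 (not isolated)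
Conditions: (S,S)-(salen)CrCl [salen = N,N'-bis(3,5-di-tert-butylsalicylidene)cyclohexane-1,2-diaminato] (5 mol%), 4 Å MS, tBuOMe, −30 °C; then TFA (cat.), CH2Cl2, 0 °C
Reagents that add atoms: none
Why: The trivalent chromium centre binds the aldehyde oxygen of 23 and the diene adds across the C=O bond in a concerted but asynchronous [4+2] cycloaddition, the C4–C5 bond running ahead of the O–C1 bond, to give acetal 25, which TFA turns into enone 26 by enol ether hydrolysis and loss of methanol. The closest known reaction type is the (salen)CrCl-catalysed enantioselective hetero-Diels–Alder reaction of this diene with unbranched aliphatic aldehydes. The six-membered dihydropyran ring closes in the cycloaddition itself, both ring bonds being made in one event; should part of the material follow a Mukaiyama aldol path, the acid closes the same ring by 6-endo oxa-conjugate addition and elimination of methanol. C5, the only new stereocentre that is kept, is set by the catalyst: the (S,S) complex is chosen to expose the Si face of the aldehyde, which gives the 5,7-syn product. The step needs facial selectivity against the weak 1,3-anti preference of the β-silyloxy aldehyde, secured by catalyst control over a substrate whose non-chelating TBS ethers and missing α-stereocentre keep its own bias small, and regioselectivity, secured by the polarity of the diene, whose nucleophilic CH2 terminus attacks the carbonyl carbon. Any C5 epimer differs from 26 in a 1,3-relationship and should be separable by chromatography at this stage.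

Step 14
Reactants: 26 (R)-2-[(2S,4R,6R,10S)-2,4,6,10-tetrakis(tert-butyldimethylsilyloxy)henicosyl]-2,3-dihydro-4H-pyran-4-one
Product: 27 (2S,4S)-2-[(2S,4R,6R,10S)-2,4,6,10-tetrakis(tert-butyldimethylsilyloxy)henicosyl]-3,4-dihydro-2H-pyran-4-ol
Conditions: NaBH4, CeCl3·7H2O, MeOH, −78 to −40 °C
Reagents that add atoms: none
Why: Luche reduction, a cerium-assisted 1,2-addition of hydride to the vinylogous ester carbonyl with axial attack, should give the cis allylic alcohol, whose new carbinol centre is removed again in step 15.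

Step 15
Reactants: 27 (2S,4S)-2-[(2S,4R,6R,10S)-2,4,6,10-tetrakis(tert-butyldimethylsilyloxy)henicosyl]-3,4-dihydro-2H-pyran-4-ol
Product: 28 (2S,6S)-2-isopropoxy-6-[(2S,4R,6R,10S)-2,4,6,10-tetrakis(tert-butyldimethylsilyloxy)henicosyl]-5,6-dihydro-2H-pyran
Conditions: PPTS (cat.), iPrOH, rt
Reagents that add atoms: propan-2-ol, CC(C)O
Why: Ferrier rearrangement, in which acid ionises the allylic alcohol to the ring-oxygen-stabilised allyl cation and isopropanol adds at C1, shifts the double bond to C2=C3 and should give mainly the axial (trans) acetal.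

Step 16
Reactants: 28 (2S,6S)-2-isopropoxy-6-[(2S,4R,6R,10S)-2,4,6,10-tetrakis(tert-butyldimethylsilyloxy)henicosyl]-5,6-dihydro-2H-pyran
Product: 29 (6S)-6-[(2S,4R,6R,10S)-2,4,6,10-tetrakis(tert-butyldimethylsilyloxy)henicosyl]-5,6-dihydro-2H-pyran-2-ol
Conditions: PPTS (cat.), acetone/H2O (10:1), rt
Reagents that add atoms: water, O
Why: Acid-catalysed acetal hydrolysis through the same oxocarbenium ion exchanges isopropoxy for hydroxyl under conditions too mild to cleave secondary TBS ethers.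

Step 17
Reactants: 29 (6S)-6-[(2S,4R,6R,10S)-2,4,6,10-tetrakis(tert-butyldimethylsilyloxy)henicosyl]-5,6-dihydro-2H-pyran-2-ol
Product: 30 (S)-6-[(2S,4R,6R,10S)-2,4,6,10-tetrakis(tert-butyldimethylsilyloxy)henicosyl]-5,6-dihydro-2H-pyran-2-one
Conditions: MnO2 (excess), CH2Cl2, rt
Reagents that add atoms: none
Why: Allylic oxidation with MnO2 converts the allylic lactol into the α,β-unsaturated δ-lactone under neutral conditions that leave the silyl ethers and C5 untouched.

Step 18
Reactants: 30 (S)-6-[(2S,4R,6R,10S)-2,4,6,10-tetrakis(tert-butyldimethylsilyloxy)henicosyl]-5,6-dihydro-2H-pyran-2-one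
Product: 31 (S)-6-[(2R,4R,6R,10S)-2,4,6,10-tetrahydroxyhenicosyl]-5,6-dihydro-2H-pyran-2-one
Conditions: 48% aq. HF, MeCN, 0 °C to rt
Reagents that add atoms: none
Why: Global desilylation with aqueous HF cleaves all four Si–O bonds under weakly acidic conditions in which the unsaturated lactone should neither open nor suffer oxa-Michael addition of the freed C7 hydroxyl.

**Compound list**

1 | 1-bromodecane | CCCCCCCCCCBr | starting material
2 | (S)-epichlorohydrin | ClC[C@@H]1CO1 | starting material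
3 | decylmagnesium bromide | CCCCCCCCCC[Mg]Br | intermediate (not isolated)
4 | (S)-1-chlorotridecan-2-ol | CCCCCCCCCCC[C@H](O)CCl | intermediate
5 | (S)-2-undecyloxirane | CCCCCCCCCCC[C@H]1CO1 | intermediate
6 | but-3-en-1-ylmagnesium bromide (commercial THF solution) | C=CCC[Mg]Br | starting material
7 | (S)-heptadec-1-en-6-ol | CCCCCCCCCCC[C@H](O)CCCC=C | intermediate
8 | (S)-tert-butyl(heptadec-1-en-6-yloxy)dimethylsilane | CCCCCCCCCCC[C@H](O[Si](C)(C)C(C)(C)C)CCCC=C | intermediate
9 | ozonide of 8, 3-[(S)-4-(tert-butyldimethylsilyloxy)pentadecyl]-1,2,4-trioxolane (mixture at the ring carbon) | CCCCCCCCCCC[C@H](O[Si](C)(C)C(C)(C)C)CCCC1OCOO1 | intermediate (not isolated)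
10 | (S)-5-(tert-butyldimethylsilyloxy)hexadecanal | CCCCCCCCCCC[C@H](O[Si](C)(C)C(C)(C)C)CCCC=O | intermediate
11 | 1-methoxy-1,3-bis(trimethylsilyloxy)buta-1,3-diene (bis-silyl dienolate of methyl acetoacetate; ketene acetal geometry not defined) | COC(O[Si](C)(C)C)=CC(=C)O[Si](C)(C)C | starting material
12 | methyl (5R,9S)-9-(tert-butyldimethylsilyloxy)-3,5-bis(trimethylsilyloxy)icos-2-enoate (enol ether geometry not defined) | CCCCCCCCCCC[C@H](O[Si](C)(C)C(C)(C)C)CCC[C@@H](O[Si](C)(C)C)CC(O[Si](C)(C)C)=CC(=O)OC | intermediate (not isolated)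
13 | methyl (5R,9S)-9-(tert-butyldimethylsilyloxy)-5-hydroxy-3-oxoicosanoate | CCCCCCCCCCC[C@H](O[Si](C)(C)C(C)(C)C)CCC[C@@H](O)CC(=O)CC(=O)OC | intermediate
14 | methyl (5R,9S)-9-(tert-butyldimethylsilyloxy)-5-(diethylboryloxy)-3-oxoicosanoate (boron chelated by the ketone oxygen) | CCCCCCCCCCC[C@H](O[Si](C)(C)C(C)(C)C)CCC[C@@H](OB(CC)CC)CC(=O)CC(=O)OC | intermediate (not isolated)
15 | methyl (3R,5R,9S)-9-(tert-butyldimethylsilyloxy)-3,5-dihydroxyicosanoate | CCCCCCCCCCC[C@H](O[Si](C)(C)C(C)(C)C)CCC[C@@H](O)C[C@@H](O)CC(=O)OC | intermediate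
16 | methyl (3R,5R,9S)-3,5,9-tris(tert-butyldimethylsilyloxy)icosanoate | CCCCCCCCCCC[C@H](O[Si](C)(C)C(C)(C)C)CCC[C@@H](O[Si](C)(C)C(C)(C)C)C[C@@H](O[Si](C)(C)C(C)(C)C)CC(=O)OC | intermediate
17 | diisobutylaluminium hemiacetal of 16 (1-methoxy-1-aluminoxy adduct, mixture at C1) | CCCCCCCCCCC[C@H](O[Si](C)(C)C(C)(C)C)CCC[C@@H](O[Si](C)(C)C(C)(C)C)C[C@@H](O[Si](C)(C)C(C)(C)C)CC(OC)O[Al](CC(C)C)CC(C)C | intermediate (not isolated)
18 | (3R,5R,9S)-3,5,9-tris(tert-butyldimethylsilyloxy)icosanal | CCCCCCCCCCC[C@H](O[Si](C)(C)C(C)(C)C)CCC[C@@H](O[Si](C)(C)C(C)(C)C)C[C@@H](O[Si](C)(C)C(C)(C)C)CC=O | intermediate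
19 | diisopinocampheylborinate of 20 | CCCCCCCCCCC[C@H](O[Si](C)(C)C(C)(C)C)CCC[C@@H](O[Si](C)(C)C(C)(C)C)C[C@@H](O[Si](C)(C)C(C)(C)C)C[C@@H](OB([C@@H]1C[C@@H]2C[C@H]([C@H]1C)C2(C)C)[C@@H]1C[C@@H]2C[C@H]([C@H]1C)C2(C)C)CC=C | intermediate (not isolated)
20 | (4S,6S,8R,12S)-6,8,12-tris(tert-butyldimethylsilyloxy)tricos-1-en-4-ol | CCCCCCCCCCC[C@H](O[Si](C)(C)C(C)(C)C)CCC[C@@H](O[Si](C)(C)C(C)(C)C)C[C@@H](O[Si](C)(C)C(C)(C)C)C[C@@H](O)CC=C | intermediate
21 | (4S,6R,8R,12S)-4,6,8,12-tetrakis(tert-butyldimethylsilyloxy)tricos-1-ene | CCCCCCCCCCC[C@H](O[Si](C)(C)C(C)(C)C)CCC[C@@H](O[Si](C)(C)C(C)(C)C)C[C@@H](O[Si](C)(C)C(C)(C)C)C[C@@H](O[Si](C)(C)C(C)(C)C)CC=C | intermediate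
22 | ozonide of 21, 3-[(2R,4R,6R,10S)-2,4,6,10-tetrakis(tert-butyldimethylsilyloxy)henicosyl]-1,2,4-trioxolane (mixture at the ring carbon) | CCCCCCCCCCC[C@H](O[Si](C)(C)C(C)(C)C)CCC[C@@H](O[Si](C)(C)C(C)(C)C)C[C@@H](O[Si](C)(C)C(C)(C)C)C[C@@H](O[Si](C)(C)C(C)(C)C)CC1OCOO1 | intermediate (not isolated)
23 | (3R,5R,7R,11S)-3,5,7,11-tetrakis(tert-butyldimethylsilyloxy)docosanal | CCCCCCCCCCC[C@H](O[Si](C)(C)C(C)(C)C)CCC[C@@H](O[Si](C)(C)C(C)(C)C)C[C@@H](O[Si](C)(C)C(C)(C)C)C[C@@H](O[Si](C)(C)C(C)(C)C)CC=O | intermediate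
24 | Danishefsky's diene, (E)-1-methoxy-3-(trimethylsilyloxy)buta-1,3-diene | CO/C=C/C(=C)O[Si](C)(C)C | starting material
25 | (2R)-6-methoxy-2-[(2S,4R,6R,10S)-2,4,6,10-tetrakis(tert-butyldimethylsilyloxy)henicosyl]-4-(trimethylsilyloxy)-3,6-dihydro-2H-pyran (mixture at the acetal carbon) | CCCCCCCCCCC[C@H](O[Si](C)(C)C(C)(C)C)CCC[C@@H](O[Si](C)(C)C(C)(C)C)C[C@@H](O[Si](C)(C)C(C)(C)C)C[C@@H](O[Si](C)(C)C(C)(C)C)C[C@@H]1CC(O[Si](C)(C)C)=CC(OC)O1 | intermediate (not isolated)
26 | (R)-2-[(2S,4R,6R,10S)-2,4,6,10-tetrakis(tert-butyldimethylsilyloxy)henicosyl]-2,3-dihydro-4H-pyran-4-one | CCCCCCCCCCC[C@H](O[Si](C)(C)C(C)(C)C)CCC[C@@H](O[Si](C)(C)C(C)(C)C)C[C@@H](O[Si](C)(C)C(C)(C)C)C[C@@H](O[Si](C)(C)C(C)(C)C)C[C@@H]1CC(=O)C=CO1 | intermediate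
27 | (2S,4S)-2-[(2S,4R,6R,10S)-2,4,6,10-tetrakis(tert-butyldimethylsilyloxy)henicosyl]-3,4-dihydro-2H-pyran-4-ol (cis) | CCCCCCCCCCC[C@H](O[Si](C)(C)C(C)(C)C)CCC[C@@H](O[Si](C)(C)C(C)(C)C)C[C@@H](O[Si](C)(C)C(C)(C)C)C[C@@H](O[Si](C)(C)C(C)(C)C)C[C@@H]1C[C@H](O)C=CO1 | intermediate
28 | (2S,6S)-2-isopropoxy-6-[(2S,4R,6R,10S)-2,4,6,10-tetrakis(tert-butyldimethylsilyloxy)henicosyl]-5,6-dihydro-2H-pyran (trans, expected major anomer; both anomers converge in step 16) | CCCCCCCCCCC[C@H](O[Si](C)(C)C(C)(C)C)CCC[C@@H](O[Si](C)(C)C(C)(C)C)C[C@@H](O[Si](C)(C)C(C)(C)C)C[C@@H](O[Si](C)(C)C(C)(C)C)C[C@@H]1CC=C[C@@H](OC(C)C)O1 | intermediate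
29 | (6S)-6-[(2S,4R,6R,10S)-2,4,6,10-tetrakis(tert-butyldimethylsilyloxy)henicosyl]-5,6-dihydro-2H-pyran-2-ol (anomeric mixture) | CCCCCCCCCCC[C@H](O[Si](C)(C)C(C)(C)C)CCC[C@@H](O[Si](C)(C)C(C)(C)C)C[C@@H](O[Si](C)(C)C(C)(C)C)C[C@@H](O[Si](C)(C)C(C)(C)C)C[C@@H]1CC=CC(O)O1 | intermediate
30 | (S)-6-[(2S,4R,6R,10S)-2,4,6,10-tetrakis(tert-butyldimethylsilyloxy)henicosyl]-5,6-dihydro-2H-pyran-2-one | CCCCCCCCCCC[C@H](O[Si](C)(C)C(C)(C)C)CCC[C@@H](O[Si](C)(C)C(C)(C)C)C[C@@H](O[Si](C)(C)C(C)(C)C)C[C@@H](O[Si](C)(C)C(C)(C)C)C[C@@H]1CC=CC(=O)O1 | intermediate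
31 | (S)-6-[(2R,4R,6R,10S)-2,4,6,10-tetrahydroxyhenicosyl]-5,6-dihydro-2H-pyran-2-one | CCCCCCCCCCC[C@H](O)CCC[C@@H](O)C[C@@H](O)C[C@@H](O)C[C@@H]1CC=CC(=O)O1 | target

**Step count and risks**

Total step count: 18. Longest linear sequence: 18 steps (1 and 2 to 31; the route is fully linear).

Steps most likely to fail:

1. Step 13. Facial selectivity may erode because the catalyst has to overrule the 1,3-anti preference of the β-silyloxy aldehyde, and slow turnover with the hindered aldehyde may let the diene hydrolyse first. The fallback closes the ring by metathesis instead of cycloaddition and sets out from 23. Brown allylation with (−)-Ipc2B(allyl) (Et2O, −78 °C; NaOH, H2O2) on the Si face would give (4S,6S,8R,10R,14S)-6,8,10,14-tetrakis(tert-butyldimethylsilyloxy)pentacos-1-en-4-ol F1. Acylation with acryloyl chloride (Et3N, DMAP, CH2Cl2, 0 °C) would give (4S,6S,8R,10R,14S)-6,8,10,14-tetrakis(tert-butyldimethylsilyloxy)pentacos-1-en-4-yl prop-2-enoate F2. Ring-closing metathesis with the second-generation Grubbs catalyst (H2IMes)(PCy3)Cl2Ru=CHPh (CH2Cl2, reflux) would then give 30, where the route is rejoined; steps 14 to 17 fall away.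

2. Step 6. Enantiofacial discrimination in the titanium-catalysed aldol may be insufficient or of the opposite sense, which would leave C11 epimers that cannot be separated from the remote C15 centre; the dienolate may also be desilylated prematurely. The fallback builds C9 and C11 by two allylborations and sets out from 10. Brown allylation with (−)-Ipc2B(allyl) would give (4R,8S)-8-(tert-butyldimethylsilyloxy)nonadec-1-en-4-ol F3. Silylation (TBSOTf, 2,6-lutidine) would give (4R,8S)-4,8-bis(tert-butyldimethylsilyloxy)nonadec-1-ene F4, and ozonolysis (O3; PPh3) would give (3R,7S)-3,7-bis(tert-butyldimethylsilyloxy)octadecanal F5. A second Brown allylation with the same reagent would give (4S,6R,10S)-6,10-bis(tert-butyldimethylsilyloxy)henicos-1-en-4-ol F6, and silylation would give (4S,6R,10S)-4,6,10-tris(tert-butyldimethylsilyloxy)henicos-1-ene F7. Ozonolysis of F7 would deliver 18, where the route is rejoined at the cost of three extra steps.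

3. Step 9. The ester may be over-reduced to the primary alcohol if the aluminium hemiacetal collapses before the quench, or left partly unreacted. The fallback uses a full reduction and re-oxidation and sets out from 16. LiBH4 (THF, MeOH, 0 °C to rt) would give (3S,5R,9S)-3,5,9-tris(tert-butyldimethylsilyloxy)icosan-1-ol F8, and Dess–Martin periodinane (NaHCO3, CH2Cl2, rt) would oxidise it to 18, where the route is rejoined.

Further compounds
F1 | step 13 | (4S,6S,8R,10R,14S)-6,8,10,14-tetrakis(tert-butyldimethylsilyloxy)pentacos-1-en-4-ol | CCCCCCCCCCC[C@H](O[Si](C)(C)C(C)(C)C)CCC[C@@H](O[Si](C)(C)C(C)(C)C)C[C@@H](O[Si](C)(C)C(C)(C)C)C[C@@H](O[Si](C)(C)C(C)(C)C)C[C@@H](O)CC=C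
F2 | step 13 | (4S,6S,8R,10R,14S)-6,8,10,14-tetrakis(tert-butyldimethylsilyloxy)pentacos-1-en-4-yl prop-2-enoate | CCCCCCCCCCC[C@H](O[Si](C)(C)C(C)(C)C)CCC[C@@H](O[Si](C)(C)C(C)(C)C)C[C@@H](O[Si](C)(C)C(C)(C)C)C[C@@H](O[Si](C)(C)C(C)(C)C)C[C@@H](OC(=O)C=C)CC=C
F3 | step 6 | (4R,8S)-8-(tert-butyldimethylsilyloxy)nonadec-1-en-4-ol | CCCCCCCCCCC[C@H](O[Si](C)(C)C(C)(C)C)CCC[C@@H](O)CC=C
F4 | step 6 | (4R,8S)-4,8-bis(tert-butyldimethylsilyloxy)nonadec-1-ene | CCCCCCCCCCC[C@H](O[Si](C)(C)C(C)(C)C)CCC[C@@H](O[Si](C)(C)C(C)(C)C)CC=C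
F5 | step 6 | (3R,7S)-3,7-bis(tert-butyldimethylsilyloxy)octadecanal | CCCCCCCCCCC[C@H](O[Si](C)(C)C(C)(C)C)CCC[C@@H](O[Si](C)(C)C(C)(C)C)CC=O
F6 | step 6 | (4S,6R,10S)-6,10-bis(tert-butyldimethylsilyloxy)henicos-1-en-4-ol | CCCCCCCCCCC[C@H](O[Si](C)(C)C(C)(C)C)CCC[C@@H](O[Si](C)(C)C(C)(C)C)C[C@@H](O)CC=C
F7 | step 6 | (4S,6R,10S)-4,6,10-tris(tert-butyldimethylsilyloxy)henicos-1-ene | CCCCCCCCCCC[C@H](O[Si](C)(C)C(C)(C)C)CCC[C@@H](O[Si](C)(C)C(C)(C)C)C[C@@H](O[Si](C)(C)C(C)(C)C)CC=C
F8 | step 9 | (3S,5R,9S)-3,5,9-tris(tert-butyldimethylsilyloxy)icosan-1-ol | CCCCCCCCCCC[C@H](O[Si](C)(C)C(C)(C)C)CCC[C@@H](O[Si](C)(C)C(C)(C)C)C[C@@H](O[Si](C)(C)C(C)(C)C)CCO
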